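**Retrosynthetic overview**
- The target is reached by cleaving two N-tosyl groups and a methyl ester from a protected 5-acetylpyrrole; the acetyl group comes from ipso-substitution of a C5–SiMe3 group, after N-Boc removal.
- The pyrrole is the only ring built (both indoles are bought intact). It is closed by a palladium heteroannulation that forms C3–C4 and N1–C5 from a β-iodo dehydrotryptophan ester and a 3-(silylethynyl)indole.
- The iodoenamide comes from a dehydrotryptophan ester (NIS), itself from Horner–Wadsworth–Emmons olefination of 1-tosylindole-3-carbaldehyde; the silylalkyne comes from Sonogashira coupling of 3-iodo-1-tosylindole.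
- Structural feature: in the pyrrole ring, N1–C2(CO2H)–C3(indol-3-yl) is the N–Cα–Cβ skeleton of a dehydrotryptophan, and C4(indol-3-yl)–C5(acetyl) is a two-carbon alkyne unit whose C5 end can carry silicon as a placeholder for the acetyl group.

Key step: step 7

Remark: pyrrole atoms are numbered as in the target (N1; C2 carries the carboxyl group, C3 and C4 the indol-3-yl groups, C5 the acetyl group). Phosphonate 3 is used as the racemate; its stereocentre is destroyed in step 2.

**Route**

Step 1
Reactants: 1 indole-3-carbaldehyde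
Product: 2 1-tosylindole-3-carbaldehyde
Conditions: TsCl, Et3N, DMAP (cat.), CH2Cl2, 0 °C → rt
Reagents that add atoms: p-toluenesulfonyl chloride, Cc1ccc(S(=O)(=O)Cl)cc1
Why: DMAP-catalysed N-sulfonylation of the acidic vinylogous-amide N–H; the tosyl group restores the electrophilicity of the aldehyde for step 2, keeps the indole nitrogen out of the palladium chemistry and deactivates the indole ring towards NIS and the acylium ion used later.

Step 2
Reactants: 2 1-tosylindole-3-carbaldehyde; 3 methyl 2-[(tert-butoxycarbonyl)amino]-2-(dimethoxyphosphoryl)acetate (racemic)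
Product: 4 methyl (Z)-2-[(tert-butoxycarbonyl)amino]-3-(1-tosylindol-3-yl)acrylate (indolyl cis to NHBoc)
Conditions: DBU, CH2Cl2, 0 °C → rt
Reagents that add atoms: none
Why: Horner–Wadsworth–Emmons olefination with an N-acyl phosphonoglycinate (Schmidt conditions), which with aryl aldehydes gives the Z dehydroamino ester; no stereocentre is formed and DBU leaves the N-tosyl group untouched.

Step 3
Reactants: 4 methyl (Z)-2-[(tert-butoxycarbonyl)amino]-3-(1-tosylindol-3-yl)acrylate
Product: 6 methyl (Z)-2-[(tert-butoxycarbonyl)amino]-3-iodo-3-(1-tosylindol-3-yl)acrylate (iodine cis to NHBoc, indolyl cis to the ester), via β-iodo N-Boc ketimine 5 (not isolated)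
Conditions: NIS, CH2Cl2, rt, dark; then Et3N, 0 °C → rt
Reagents that add atoms: N-iodosuccinimide, O=C1CCC(=O)N1I
Why: Electrophilic β-iodination of the enamide gives the α-imino β-iodo ester 5, and amine-induced imine-to-enamine tautomerisation (the established halogenation/tautomerisation sequence of N-acyl dehydroamino esters) returns the conjugated iodoenamide, whose geometry is decided in the tautomerisation and responds to the amine chosen, so that 6 should be obtainable as the main isomer and freed of any E isomer by chromatography, while the deactivated N-tosylindole ring does not compete for NIS.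

Step 4
Reactants: 7 indole
Product: 8 3-iodoindole
Conditions: I2, KOH, DMF, rt
Reagents that add atoms: iodine, II
Why: Electrophilic aromatic iodination of the indolide anion at its most nucleophilic carbon, C3; the sensitive product is precipitated with water and used at once.

Step 5
Reactants: 8 3-iodoindole
Product: 9 3-iodo-1-tosylindole
Conditions: NaH, THF, 0 °C; then TsCl, 0 °C → rt
Reagents that add atoms: p-toluenesulfonyl chloride, Cc1ccc(S(=O)(=O)Cl)cc1
Why: N-sulfonylation of the sodium indolide, which also turns the light- and acid-sensitive iodoindole into a stable crystalline aryl iodide.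

Step 6
Reactants: 9 3-iodo-1-tosylindole; 10 ethynyltrimethylsilane
Product: 11 1-tosyl-3-[(trimethylsilyl)ethynyl]indole
Conditions: PdCl2(PPh3)2 (cat.), CuI (cat.), Et3N, THF, rt
Reagents that add atoms: none
Why: Sonogashira coupling of an electron-poor heteroaryl iodide with a terminal alkyne, run at room temperature so that the C–Si bond is kept.

Step 7
Reactants: 6 methyl (Z)-2-[(tert-butoxycarbonyl)amino]-3-iodo-3-(1-tosylindol-3-yl)acrylate; 11 1-tosyl-3-[(trimethylsilyl)ethynyl]indole
Product: 12 methyl 1-(tert-butoxycarbonyl)-3,4-bis(1-tosylindol-3-yl)-5-(trimethylsilyl)pyrrole-2-carboxylate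
Conditions: Pd(OAc)2 (10 mol %), LiCl, K2CO3, dry DMF, 80 °C (11 in 1.5-fold excess)
Reagents that add atoms: none
Why: Pd(OAc)2 is reduced in the flask to zerovalent palladium, which adds oxidatively to the vinyl C–I bond of 6 with retention of geometry, and the vinylpalladium halide then adds syn across the alkyne of 11, forming C3–C4 and leaving the metal on the silyl-bearing carbon. The carbamate N–H, acidified by the neighbouring ester, is deprotonated by K2CO3 and displaces halide on divalent palladium to give a six-membered azapalladacycle, and C–N reductive elimination forms N1–C5, releases the aromatic pyrrole and returns zerovalent palladium. The closest known chemistry is the Larock heteroannulation of 2-iodoanilides and its extension to 2-amino-3-iodoacrylates, which gives pyrrole-2-carboxylates with internal alkynes. The ring is closed as a [3+2] annulation in which the N1–C2–C3 unit of 6 is joined to the two alkyne carbons, first by C–C and then by C–N bond formation, and no stereocentre is created. Two selectivities are needed: the orientation of insertion is secured by the SiMe3 group, which in such carbopalladations takes the carbon that stays on palladium and therefore ends next to nitrogen, and the cis relation of nitrogen and palladium is secured by the Z geometry of 6. The N-tosyl groups keep both indole nitrogens out of the catalytic cycle, and the silyl group also masks the alkyne terminus so that no Sonogashira-type pathway is open.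

Step 8
Reactants: 12 methyl 1-(tert-butoxycarbonyl)-3,4-bis(1-tosylindol-3-yl)-5-(trimethylsilyl)pyrrole-2-carboxylate
Product: 13 methyl 3,4-bis(1-tosylindol-3-yl)-5-(trimethylsilyl)-1H-pyrrole-2-carboxylate
Conditions: 1,2-dichlorobenzene, 180 °C, N2
Reagents that add atoms: none
Why: Thermolytic cleavage of a pyrrole N-Boc group (loss of isobutene, then decarboxylation) under neutral conditions, which spares the acid-labile C5–Si bond and is placed before the Lewis acid step so that no tert-butyl cation forms next to AlCl3 and the more nucleophilic N–H pyrrole is the acylation substrate.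

Step 9
Reactants: 13 methyl 3,4-bis(1-tosylindol-3-yl)-5-(trimethylsilyl)-1H-pyrrole-2-carboxylate
Product: 14 methyl 5-acetyl-3,4-bis(1-tosylindol-3-yl)-1H-pyrrole-2-carboxylate
Conditions: AcCl, AlCl3, CH2Cl2, −20 → 0 °C; then ice/1 M HCl
Reagents that add atoms: acetyl chloride, CC(=O)Cl
Why: Friedel–Crafts ipso-acyldesilylation, in which the acylium ion attacks the silyl-bearing α-carbon through a β-silyl-stabilised cation and SiMe3 leaves as Me3SiCl; every other pyrrole carbon is substituted, the tosylindoles are deactivated, and any protodesilylated material has only C5 free and should be acetylated at the same carbon.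

Step 10
Reactants: 14 methyl 5-acetyl-3,4-bis(1-tosylindol-3-yl)-1H-pyrrole-2-carboxylate
Product: 15 5-acetyl-3,4-bis(1H-indol-3-yl)-1H-pyrrole-2-carboxylic acid (target)
Conditions: KOH, MeOH/THF/H2O, 65 °C; then 1 M HCl to pH 3, 0 °C
Reagents that add atoms: potassium hydroxide, [K+].[OH-]
Why: Hydroxide cleaves both N-sulfonyl indoles by attack at sulfur (indolide as leaving group) and saponifies the methyl ester, while the pyrrolide anion formed under the conditions shields the acetyl group from condensation and cold acidification liberates the acid without decarboxylation.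

**Compound list**
1 | indole-3-carbaldehyde | O=Cc1c[nH]c2ccccc12 | starting material
2 | 1-tosylindole-3-carbaldehyde | O=Cc1cn(S(=O)(=O)c2ccc(C)cc2)c2ccccc12 | intermediate
3 | methyl 2-[(tert-butoxycarbonyl)amino]-2-(dimethoxyphosphoryl)acetate, racemic | COC(=O)C(NC(=O)OC(C)(C)C)P(=O)(OC)OC | starting material
4 | methyl (Z)-2-[(tert-butoxycarbonyl)amino]-3-(1-tosylindol-3-yl)acrylate | COC(=O)/C(NC(=O)OC(C)(C)C)=C/c1cn(S(=O)(=O)c2ccc(C)cc2)c2ccccc12 | intermediate
5 | methyl 2-[(tert-butoxycarbonyl)imino]-3-iodo-3-(1-tosylindol-3-yl)propanoate, racemic, imine geometry undefined | COC(=O)C(=NC(=O)OC(C)(C)C)C(I)c1cn(S(=O)(=O)c2ccc(C)cc2)c2ccccc12 | intermediate (not isolated)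
6 | methyl (Z)-2-[(tert-butoxycarbonyl)amino]-3-iodo-3-(1-tosylindol-3-yl)acrylate | COC(=O)/C(NC(=O)OC(C)(C)C)=C(/I)c1cn(S(=O)(=O)c2ccc(C)cc2)c2ccccc12 | intermediate
7 | indole | c1ccc2[nH]ccc2c1 | starting material
8 | 3-iodoindole | Ic1c[nH]c2ccccc12 | intermediate
9 | 3-iodo-1-tosylindole | Cc1ccc(S(=O)(=O)n2cc(I)c3ccccc32)cc1 | intermediate
10 | ethynyltrimethylsilane | C[Si](C)(C)C#C | starting material
11 | 1-tosyl-3-[(trimethylsilyl)ethynyl]indole | C[Si](C)(C)C#Cc1cn(S(=O)(=O)c2ccc(C)cc2)c2ccccc12 | intermediate
12 | methyl 1-(tert-butoxycarbonyl)-3,4-bis(1-tosylindol-3-yl)-5-(trimethylsilyl)pyrrole-2-carboxylate | COC(=O)c1n(C(=O)OC(C)(C)C)c([Si](C)(C)C)c(-c2cn(S(=O)(=O)c3ccc(C)cc3)c3ccccc23)c1-c1cn(S(=O)(=O)c2ccc(C)cc2)c2ccccc12 | intermediate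
13 | methyl 3,4-bis(1-tosylindol-3-yl)-5-(trimethylsilyl)-1H-pyrrole-2-carboxylate | COC(=O)c1[nH]c([Si](C)(C)C)c(-c2cn(S(=O)(=O)c3ccc(C)cc3)c3ccccc23)c1-c1cn(S(=O)(=O)c2ccc(C)cc2)c2ccccc12 | intermediate
14 | methyl 5-acetyl-3,4-bis(1-tosylindol-3-yl)-1H-pyrrole-2-carboxylate | COC(=O)c1[nH]c(C(C)=O)c(-c2cn(S(=O)(=O)c3ccc(C)cc3)c3ccccc23)c1-c1cn(S(=O)(=O)c2ccc(C)cc2)c2ccccc12 | intermediate
15 | 5-acetyl-3,4-bis(1H-indol-3-yl)-1H-pyrrole-2-carboxylic acid | CC(=O)c1[nH]c(C(=O)O)c(-c2c[nH]c3ccccc23)c1-c1c[nH]c2ccccc12 | target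

**Step count**
Total: 10 steps. Longest linear sequence: 7 steps (steps 1, 2, 3, 7, 8, 9, 10; the branch through steps 4, 5, 6 is equally long).

**Steps most likely to fail**

Step 7. Insertion of the fully substituted vinylpalladium into the hindered silylalkyne may be slow, so that reduction of the C–I bond or loss of alkene geometry outruns annulation. Carbonate may cleave the alkynyl C–Si bond, and C–N reductive elimination at a nitrogen that ends between SiMe3 and CO2Me may be sluggish. The fallback sets out from 11 and comes back at 14; it moves the annulation to the unhindered parent iodide and brings in the C3 indolyl group afterwards. Commercial methyl 2-[(tert-butoxycarbonyl)amino]acrylate is iodinated (NIS, CH2Cl2; then Et3N) through methyl 2-[(tert-butoxycarbonyl)imino]-3-iodopropanoate F1 to methyl (Z)-2-[(tert-butoxycarbonyl)amino]-3-iodoacrylate F2. F2 and 11 under the conditions of step 7 should give methyl 1-(tert-butoxycarbonyl)-4-(1-tosylindol-3-yl)-5-(trimethylsilyl)pyrrole-2-carboxylate F3. Thermolysis as in step 8 gives methyl 4-(1-tosylindol-3-yl)-5-(trimethylsilyl)-1H-pyrrole-2-carboxylate F4, and ipso-acetylation as in step 9 gives methyl 5-acetyl-4-(1-tosylindol-3-yl)-1H-pyrrole-2-carboxylate F5. Bromination of the one free pyrrole carbon, C3 (NBS, DMF, 0 °C), gives methyl 5-acetyl-3-bromo-4-(1-tosylindol-3-yl)-1H-pyrrole-2-carboxylate F6. Suzuki–Miyaura coupling of F6 (Pd(OAc)2, SPhos, K3PO4, toluene/H2O, 90 °C) with 3-(4,4,5,5-tetramethyl-1,3,2-dioxaborolan-2-yl)-1-tosylindole F7, made from 9 by Miyaura borylation (bis(pinacolato)diboron, PdCl2(dppf), KOAc, dioxane, 80 °C), delivers 14.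

Step 3. The tautomerisation of imine 5 may deliver mainly the geometric isomer with iodine trans to nitrogen, and the iodide may isomerise or lose iodine on handling in light. The fallback sets out from 4 and comes back at 12; it replaces the iodide by the configurationally sturdier bromide. Bromination of 4 (NBS, CH2Cl2, rt) gives methyl 3-bromo-2-[(tert-butoxycarbonyl)imino]-3-(1-tosylindol-3-yl)propanoate F8, which is not isolated. DABCO-induced tautomerisation, whose geometric course on β-aryl dehydroamino esters can be steered by the amine, gives methyl (Z)-3-bromo-2-[(tert-butoxycarbonyl)amino]-3-(1-tosylindol-3-yl)acrylate F9 (bromine cis to NHBoc). F9 is annulated with 11 under a phosphine-ligated catalyst suited to vinyl bromides (Pd(OAc)2, tri-tert-butylphosphonium tetrafluoroborate, K2CO3, DMF, 100 °C) to give 12.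

Step 9. Protodesilylation by HCl may run ahead of acylation, and the Lewis acid may promote over-acylation on the benzo rings of the tosylindoles or at the pyrrole nitrogen. The fallback sets out from 13 and comes back at 14; it avoids Friedel–Crafts chemistry altogether. Ipso-iododesilylation of 13 (ICl, CH2Cl2, −78 → 0 °C) gives methyl 5-iodo-3,4-bis(1-tosylindol-3-yl)-1H-pyrrole-2-carboxylate F10. Stille coupling with tributyl(1-ethoxyvinyl)stannane (PdCl2(PPh3)2, toluene, 100 °C) gives methyl 5-(1-ethoxyvinyl)-3,4-bis(1-tosylindol-3-yl)-1H-pyrrole-2-carboxylate F11. Hydrolysis of the enol ether (1 M HCl, THF, rt) unmasks the methyl ketone of 14.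

Further compounds
F1 | step 7 | methyl 2-[(tert-butoxycarbonyl)imino]-3-iodopropanoate | COC(=O)C(=NC(=O)OC(C)(C)C)CI
F2 | step 7 | methyl (Z)-2-[(tert-butoxycarbonyl)amino]-3-iodoacrylate | COC(=O)/C(NC(=O)OC(C)(C)C)=C/I
F3 | step 7 | methyl 1-(tert-butoxycarbonyl)-4-(1-tosylindol-3-yl)-5-(trimethylsilyl)pyrrole-2-carboxylate | COC(=O)c1cc(-c2cn(S(=O)(=O)c3ccc(C)cc3)c3ccccc23)c([Si](C)(C)C)n1C(=O)OC(C)(C)C
F4 | step 7 | methyl 4-(1-tosylindol-3-yl)-5-(trimethylsilyl)-1H-pyrrole-2-carboxylate | COC(=O)c1cc(-c2cn(S(=O)(=O)c3ccc(C)cc3)c3ccccc23)c([Si](C)(C)C)[nH]1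
F5 | step 7 | methyl 5-acetyl-4-(1-tosylindol-3-yl)-1H-pyrrole-2-carboxylate | COC(=O)c1cc(-c2cn(S(=O)(=O)c3ccc(C)cc3)c3ccccc23)c(C(C)=O)[nH]1
F6 | step 7 | methyl 5-acetyl-3-bromo-4-(1-tosylindol-3-yl)-1H-pyrrole-2-carboxylate | COC(=O)c1[nH]c(C(C)=O)c(-c2cn(S(=O)(=O)c3ccc(C)cc3)c3ccccc23)c1Br
F7 | step 7 | 3-(4,4,5,5-tetramethyl-1,3,2-dioxaborolan-2-yl)-1-tosylindole | Cc1ccc(S(=O)(=O)n2cc(B3OC(C)(C)C(C)(C)O3)c3ccccc32)cc1
F8 | step 3 | methyl 3-bromo-2-[(tert-butoxycarbonyl)imino]-3-(1-tosylindol-3-yl)propanoate, racemic | COC(=O)C(=NC(=O)OC(C)(C)C)C(Br)c1cn(S(=O)(=O)c2ccc(C)cc2)c2ccccc12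
F9 | step 3 | methyl (Z)-3-bromo-2-[(tert-butoxycarbonyl)amino]-3-(1-tosylindol-3-yl)acrylate | COC(=O)/C(NC(=O)OC(C)(C)C)=C(/Br)c1cn(S(=O)(=O)c2ccc(C)cc2)c2ccccc12
F10 | step 9 | methyl 5-iodo-3,4-bis(1-tosylindol-3-yl)-1H-pyrrole-2-carboxylate | COC(=O)c1[nH]c(I)c(-c2cn(S(=O)(=O)c3ccc(C)cc3)c3ccccc23)c1-c1cn(S(=O)(=O)c2ccc(C)cc2)c2ccccc12
F11 | step 9 | methyl 5-(1-ethoxyvinyl)-3,4-bis(1-tosylindol-3-yl)-1H-pyrrole-2-carboxylate | CCOC(=C)c1[nH]c(C(=O)OC)c(-c2cn(S(=O)(=O)c3ccc(C)cc3)c3ccccc23)c1-c1cn(S(=O)(=O)c2ccc(C)cc2)c2ccccc12
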